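Early on, the alder flask shows a lag, with 9.0% product at 0.500 d, then a fast rise to 43.8% at 1.67 d, and by 8.00 d it stands at 69.3% and has nearly stopped.

common to all: solid substrate 2.6 M; free catalyst 13 mM
- alder: the very flask that is asked about, followed so far
- flask: time 8.0 d

- alder (time / d: product / %): 0.500: 9.0; 1.67: 43.8; 3.00: 59.4; 4.00: 63.4; 6.00: 68.6; 8.00: 69.3

(each reading ± 1 percentage point)

- winter: at 8.0 d add free catalyst, 100% of the amount charged, then wait 15 d
- midnight: change nothing and wait 15 d more
- noon: at 8.0 d take out 90% of the product then present, then wait 15 d

- as a solid, counted per litre of solution: solid substrate
- removed product is counted in
- the numbers in the tables scatter with a standard deviation of 1 percentage point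
- at the start none of the solid substrate is in solution
- additions bring no volume worth counting

* product, in percent of the solid substrate first charged, at 8.0 d
* which option adds most product ("none" when 2 percentage points or less is all one gets) (winter / midnight / noon / none)
* product present, with what was taken out counted in, in percent of the solid substrate first charged, after winter
* product present, with what was taken out counted in, in percent of the solid substrate first charged, after noon

Two chemists read that stall differently. One calls it a balance (an equilibrium) between product and the unconverted rest. On that view fresh catalyst changes nothing, while noon, with 90% of the product taken out, climbs back to 88.4%. The other calls it catalyst deactivation: the free catalyst dies during the run, so noon and midnight stay at the last reading and winter pays.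

I hold the second view, and I reckon it this way. Alder's unconverted share of 30.7% gives 1.18 for the reach of a charge, the natural logarithm of the factor by which one charge of catalyst shrinks the unconverted share before it stops working. A second equal charge would shrink that share by the same factor, which puts winter at 90.6%.

But alder's charge was ageing during the lag, so I go round once more. Taking the solid as dissolved by 1.67 d, the reach still to come was 0.605 there and 0.280 at 3.00 d, which reads as a decay of 0.580 d⁻¹. Carried back to the start, this gives a fresh charge a reach of 1.59, and winter reaches 93.8%. These are readings, with their scatter of 1 percentage point. For now I commit to about the last reading.

The forecast takes the same side, with 69.8% now, winter as best, 70.5% after noon and 96% after winter, which is higher than my 93.8%, saying fresh catalyst “should consume most of the remaining 30, giving about 97”.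

The flask gives 68.7% at 8.0 d, and winter wins with 95.2%, adding 26 points, while noon ends at 69.0%.

    starting material → intermediate (k = 0.960 h⁻¹)
    free catalyst + intermediate → free catalyst + product (k = 4.00 M⁻¹ h⁻¹)
    free catalyst → spent catalyst (k = 0.0280 h⁻¹)
    solid substrate ⇌ starting material, rate k4*(cs4 - [starting material]) while solid is left; crystals form when [starting material] > cs4 (solubility = 0.490 M, k = 0.210 h⁻¹)

Free catalyst stands at 0.463% of its charge at 8.00 d, and the untouched flask still shows 69.0% at 80.0 d, a flat reading that both views expect, but noon ends at 69.0%, not at the balance view's 88.4%. Winter's charge shrank the unconverted share from 31.3% to 4.80%, a reach of 1.88, against my 1.59 and alder's 1.18. Scaled by the catalyst charged, alder's reach becomes 0.472 for a neighbour flask charged with 0.0052 M of free catalyst, which means 37.6% product, and that flask holds 37.8% at 8.0 d.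

(The data were computed with constants of no real substance, and the scatter is random.)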